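The enzyme is not used up by a round: free enzyme, first complex, loaded enzyme and second complex pass into one another, and their sum drops by whatever becomes spent catalyst.

    starting material + free enzyme ⇌ first complex (K1 = 430 M⁻¹, k1 = 5.1 × 10⁵ M⁻¹ min⁻¹)
    first complex → loaded enzyme + first product (k2 = 1000 min⁻¹)
    second substrate + loaded enzyme ⇌ second complex (K3 = 1.3 M⁻¹, k3 = 1.6 × 10⁵ M⁻¹ min⁻¹)
    second complex → free enzyme + target (k4 = 7200 min⁻¹)
    free enzyme + impurity → spent catalyst (k5 = 2.8 × 10⁵ M⁻¹ min⁻¹)
    target ⇌ isomer of the product (K6 = 0.74, k6 = 0.082 min⁻¹)

| flask | starting material | second substrate | free enzyme | impurity | time |
|---|---|---|---|---|---|
| ash | 0.10 M | 2.50 equiv | 0.03 mol% | 8.2 µM | 6.0 min |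
| birch | 0.10 M | 2.50 equiv | 0.09 mol% | 8.2 µM | 6.0 min |
| larch | 0.10 M | 2.50 equiv | 0.01 mol% | 8.2 µM | 6.0 min |

- which of these there is most of at the end, counted by the starting material in it, ash (isomer of the product / starting material / first complex / target)
- which of these there is most of at the end, counted by the starting material in it, birch (isomer of the product / starting material / first complex / target)
- which of these there is most of at the end, counted by the starting material in it, larch (isomer of the product / starting material / first complex / target)
- final amount of the leader among these, as a percentage of the starting material charged, in ash
- final amount of the leader among these, as a percentage of the starting material charged, in birch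
- final amount of the leader among these, as a percentage of the starting material charged, in larch

Let us turn the question round: what would have to be true for starting material to lead at the end? If less than half the charge has been converted, starting material holds over half, while target, which shares the converted part with its isomer, holds under half. So we ask how much one charge of enzyme can convert in the time, and we start by timing one round at the opening concentrations, with c(starting material) = 0.10 M.

First complex breaking: 0.00100 min

Second complex breaking: 1.39 × 10⁻⁴ min

Free enzyme meeting starting material, counting meetings that fall back: 4.29 × 10⁻⁵ min

Loaded enzyme meeting second substrate, counted the same way: 4.52 × 10⁻⁴ min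

Whole round: 0.00163 min, or 613 min⁻¹ rounds per enzyme.

The breaking of first complex is the longest leg, the nearest thing here to a rate-limiting step.

Loading times time over round time gives, for larch, 0.367. We carry this as the reach, the share of the charge that the charged enzyme would turn over in the time at its opening pace.

Ash: 1.10

Birch: 3.30

Along a run both substrates fall and impurity takes enzyme, so we treat the reach as a ceiling on conversion, not a figure for it. Larch stands below the half, so we expect starting material to lead there, with at least 63.3% left.

Ash and birch stand above the half, so that test does not answer for them. Impurity could take 27.3% of the catalyst in ash and 9.11% in birch. Cutting the reach by those shares at once still leaves 0.800 and 3.00, both above the half. But a ceiling above the half is no floor on conversion, so these figures only leave room for target to lead in both, and by hand we leave those two flasks open.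

The forecast gives target at 70.1% in ash, target at 73.8% in birch and starting material at 69.7% in larch, reasoning that “Only free enzyme (about 3%) meets the impurity”.

The flasks end with target at 70.2% in ash, target at 73.8% in birch and starting material at 69.7% in larch. Larch then holds 28.8% of its catalyst as spent catalyst. Larch converted 30.3% of its charge, which is 0.826 of its reach. The neighbour of larch charged with 0.025 mol% of free enzyme has a reach of 0.918. Taking the same part of that reach leaves 24.2% of the starting material, and that flask ends with 26.8%.

The rate constants are those of an exercise; the run is a simulation.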